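## Retrosynthetic overview

1. Target ⇐ 18-hydroxyandrograpanin: C17–O bond formation on the exocyclic C8=C17 alkene (epoxidation), then a 1,2-hydride shift that sets C8 with the formyl group equatorial.
2. 18-Hydroxyandrograpanin ⇐ andrograpanin: hydroxyl-directed conversion of the C18 methyl C–H into C18–O through a silicon tether on 19-OH.
3. Andrograpanin ⇐ 14-deoxyandrographolide: removal of 3-OH through the 3,19-cyclic thionocarbonate.
4. 14-Deoxyandrographolide ⇐ andrographolide: reductive 1,3-transposition of the allylic alcohol through a transient C14–N bond (allylic diazene).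
5. Ring A, ring B and the lactone ring are carried intact from andrographolide and no C–C bond is made. Only transient heterocycles are formed, in the order dioxanethione, oxasilolane, spiro-epoxide.

Assumption: andrographolide, the bulk isolate of Andrographis paniculata, is taken as the cheap commercial starting material; atom numbers are those of the ent-labdane skeleton (C1–C20).

## Route

Step 1
Reactants: 1 andrographolide
Product: 5 14-deoxyandrographolide, via C14 sulfonylhydrazone adduct 2 (not isolated), via C14 sulfonylhydrazine 3 (not isolated), via allylic diazene 4 (not isolated)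
Conditions: N-isopropylidene-N′-(2-nitrobenzenesulfonyl)hydrazine (IPNBSH, 1.2 equiv), PPh3 (2.5 equiv), DEAD (2.5 equiv), THF, 0 → 23 °C; then CF3CH2OH/H2O (1:1), 23 °C
Reagents that add atoms: none
Why: Only the allylic C14–OH can undergo Mitsunobu displacement (C19 is neopentylic and C3 is flanked by the quaternary C4, so their phosphorus adducts revert on work-up); hydrazone hydrolysis and loss of sulfinic acid give the monoalkyl diazene, whose retro-ene loss of N2 delivers H to C12 and moves the alkene into the lactone ring (Myers–Movassaghi reductive 1,3-transposition), with no new stereocentre.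

Step 2
Reactants: 5 14-deoxyandrographolide
Product: 6 14-deoxyandrographolide 3,19-cyclic thionocarbonate
Conditions: TCDI (1.5 equiv), DMAP (0.2 equiv), THF, 65 °C
Reagents that add atoms: 1,1′-thiocarbonyldiimidazole (TCDI), S=C(n1ccnc1)n1ccnc1
Why: The gauche pair of equatorial 3-OH and axial 19-CH2OH closes a six-membered 1,3-dioxane-2-thione by double thioacyl transfer, the same ring topology as the easily formed 3,19-acetonide; no stereocentre is touched.

Step 3
Reactants: 6 14-deoxyandrographolide 3,19-cyclic thionocarbonate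
Product: 8 andrograpanin, via S-stannyl thiocarbonate 7 (not isolated)
Conditions: Bu3SnH (1.5 equiv), AIBN (0.2 equiv), toluene, 100 °C; then aq. NaHCO3/MeOH, 23 °C
Reagents that add atoms: none
Why: Barton–McCombie-type deoxygenation of a cyclic thionocarbonate: the stannyl radical adds to sulfur, the adduct fragments at the C3–O bond (secondary radical, not the primary C19–O bond), H-atom transfer gives CH2 at C3, and hydrolysis of the S-stannyl thiocarbonate frees 19-OH; no stereocentre is formed.

Step 4
Reactants: 8 andrograpanin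
Product: 11 18-hydroxyandrograpanin, via 19-O-diethylsilyl ether 9 (not isolated), via spiro-oxasilolane 10 (not isolated)
Conditions: Et2SiH2 (1.5 equiv), [Ir(cod)OMe]2 (0.5 mol %), THF, 23 °C; evaporate; [Ir(cod)OMe]2 (2 mol %), 3,4,7,8-tetramethyl-1,10-phenanthroline (Me4phen, 5 mol %), norbornene (1.5 equiv), THF, 100 °C; then 30% H2O2, KHCO3, THF/MeOH, 40 °C
Reagents that add atoms: hydrogen peroxide, OO
Why: Proposed new method: a primary, neopentylic carbinol serves as the anchor of a diethyl(hydrido)silyl tether for iridium-catalysed dehydrogenative γ-C(sp3)–H silylation, run in the presence of a 1,1-disubstituted alkene and a butenolide. The iridium silyl species formed by Si–H oxidative addition cleaves the nearest primary C–H bond (the equatorial C18 methyl on the same quaternary carbon, five-membered transition state) in preference to the secondary C3–H2, the tertiary C5–H and the δ-C20 methyl (six-membered). C–Si reductive elimination closes the spiro-oxasilolane, and strained norbornene, far more reactive than the hindered exocyclic alkene or the electron-poor butenolide, takes up the H2. The quaternary C4 (Thorpe–Ingold compression, no silyl-ether redistribution) should compensate for the missing carbinol substituents. Tamao–Fleming oxidation then turns C18–Si into C18–OH, and C4 becomes non-stereogenic. Closest known reaction type: the (hydrido)silyl-ether-directed, iridium/phenanthroline-catalysed γ-C–H silylation of secondary and tertiary alcohols followed by Tamao–Fleming oxidation to 1,3-diols.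

Step 5
Reactants: 11 18-hydroxyandrograpanin
Product: 14 18,19-dihydroxy-17-oxo-ent-labd-13-en-16,15-olide (target CNP0332660.1), via 8,17-epoxide 12 (not isolated), via axial C8-epimeric aldehyde 13 (not isolated)
Conditions: DMDO (1.2 equiv), acetone, 0 °C; evaporate; BF3·OEt2 (0.3 equiv), CH2Cl2, −78 °C; then DBU (0.5 equiv), CH2Cl2, 23 °C
Reagents that add atoms: dimethyldioxirane (DMDO), CC1(C)OO1
Why: Electrophilic DMDO epoxidises only the electron-rich exocyclic alkene, from the face opposite the axial C10 methyl; BF3-promoted Meinwald rearrangement opens the tertiary C8–O bond and the 1,2-hydride shift from C17 with inversion at C8 gives the equatorial aldehyde, while DBU equilibrates any axial epimer 13 to the thermodynamically favoured equatorial CHO (no syn-diaxial clash with the C10 methyl).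

## Compound list

1 | andrographolide | C[C@@]12CC[C@H]([C@@]([C@H]1CCC(=C)[C@H]2C/C=C/3\[C@@H](COC3=O)O)(C)CO)O | starting material
2 | C14 N-isopropylidene-N′-(2-nitrobenzenesulfonyl)hydrazide adduct of 1 (C14 inverted) | C[C@@]12CC[C@H]([C@@]([C@H]1CCC(=C)[C@H]2C/C=C/3\[C@H](COC3=O)N(N=C(C)C)S(=O)(=O)c4ccccc4[N+](=O)[O-])(C)CO)O | intermediate
3 | C14 N-(2-nitrobenzenesulfonyl)hydrazine (hydrazone hydrolysed) | C[C@@]12CC[C@H]([C@@]([C@H]1CCC(=C)[C@H]2C/C=C/3\[C@H](COC3=O)N(N)S(=O)(=O)c4ccccc4[N+](=O)[O-])(C)CO)O | intermediate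
4 | C14 allylic monoalkyl diazene | C[C@@]12CC[C@H]([C@@]([C@H]1CCC(=C)[C@H]2C/C=C/3\[C@H](COC3=O)N=N)(C)CO)O | intermediate
5 | 14-deoxyandrographolide (3,19-dihydroxy-ent-labda-8(17),13-dien-16,15-olide) | C[C@@]12CC[C@H]([C@@]([C@H]1CCC(=C)[C@H]2CCC3=CCOC3=O)(C)CO)O | intermediate
6 | 14-deoxyandrographolide 3,19-cyclic thionocarbonate | C[C@@]12CC[C@H]3OC(=S)OC[C@@]3(C)[C@H]1CCC(=C)[C@H]2CCC1=CCOC1=O | intermediate
7 | O-(andrograpanin-19-yl) S-tributylstannyl thiocarbonate | C[C@@]12CCC[C@@]([C@H]1CCC(=C)[C@H]2CCC1=CCOC1=O)(C)COC(=O)S[Sn](CCCC)(CCCC)CCCC | intermediate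
8 | andrograpanin (3,14-dideoxyandrographolide; axial 19-CH2OH, equatorial C18 methyl) | C[C@@]12CCC[C@@]([C@H]1CCC(=C)[C@H]2CCC1=CCOC1=O)(C)CO | intermediate
9 | 19-O-(diethylsilyl)andrograpanin | C[C@@]12CCC[C@@]([C@H]1CCC(=C)[C@H]2CCC1=CCOC1=O)(C)CO[SiH](CC)CC | intermediate
10 | spiro-oxasilolane at C4 (C18–SiEt2–O–C19) | C[C@@]12CCC[C@@]3([C@H]1CCC(=C)[C@H]2CCC1=CCOC1=O)C[Si](CC)(CC)OC3 | intermediate
11 | 18-hydroxyandrograpanin (18,19-dihydroxy-ent-labda-8(17),13-dien-16,15-olide) | C[C@@]12CCCC(CO)(CO)[C@H]1CCC(=C)[C@H]2CCC1=CCOC1=O | intermediate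
12 | 8,17-epoxide of 11 (oxygen equatorial, CH2 axial at C8) | C[C@@]12CCCC(CO)(CO)[C@H]1CC[C@@]3(CO3)[C@H]2CCC1=CCOC1=O | intermediate
13 | C8 epimer of the target (axial formyl) | C[C@@]12CCCC(CO)(CO)[C@H]1CC[C@@H](C=O)[C@H]2CCC1=CCOC1=O | intermediate
14 | 18,19-dihydroxy-17-oxo-ent-labd-13-en-16,15-olide (CNP0332660.1; equatorial 8-formyl, trans to the C10 methyl) | C[C@@]12CCCC(CO)(CO)[C@H]1CC[C@H](C=O)[C@H]2CCC1=CCOC1=O | target

## Step count and risks

Total step count: 5. Longest linear sequence: 5 steps (1 → 5 → 6 → 8 → 11 → 14).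

The three steps most likely to fail are steps 1, 4 and 5.

**Step 1 (Mitsunobu chemoselectivity on the free triol; SN2 against SN2′ at the Baylis–Hillman-type alcohol).** The fallback sets out from 1 and comes back at 5, replacing the C–N route by an ionic hydride transposition. Compound 1 is peracetylated (Ac2O, DMAP, pyridine, 0 → 23 °C) to 3,14,19-tri-O-acetylandrographolide F1. NaBH4 (MeOH/THF, 0 °C) then delivers hydride to C12 with SN2′ loss of the C14 acetate, the standard reduction of Morita–Baylis–Hillman acetates, to give 3,19-di-O-acetyl-14-deoxyandrographolide F2. K2CO3/MeOH removes the two acetates to give 5.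

**Step 4 (the proposed new step).** The risks are redistribution of the primary silyl ether, slow cyclometalation, and hydrosilylation or isomerisation of the alkene or butenolide. The fallback uses the established substrate class, a secondary carbinol next to a gem-disubstituted carbon as in 3-hydroxy-4,4-dimethyl terpenoids; it still runs the silylation next to the alkene and butenolide, so it answers the directing-group risk only. It sets out from 5 (steps 2 and 3 are then not used) and comes back at 11.
- 5 is silylated at the primary hydroxyl (TBSCl, imidazole, DMF) to 19-O-TBS-14-deoxyandrographolide F3.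
- The equatorial 3-OH is converted (Et2SiH2, [Ir(cod)OMe]2) into 3-O-diethylsilyl ether F4.
- F4 is cyclised ([Ir(cod)OMe]2, Me4phen, norbornene, THF, 100 °C) onto the gauche equatorial C18 methyl to give 3-O,C18-oxasilolane F5.
- Tamao–Fleming oxidation (H2O2, KHCO3) gives 3,18-diol F6.
- TCDI closes 3,18-cyclic thionocarbonate F7.
- Bu3SnH/AIBN cleaves the secondary C3–O bond to give O18 S-stannyl thiocarbonate F8, which is hydrolysed to 18-hydroxy-19-O-TBS-andrograpanin F9.
- TBAF (THF) removes the silyl ether to give 11.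

**Step 5 (epoxide rearrangement beside a free 1,3-diol: acetalisation with the new aldehyde, or elimination to allylic alcohols).** The fallback sets out from 11 and comes back at 14, replacing the rearrangement by hydroboration and oxidation.
- 11 is protected (2,2-dimethoxypropane, PPTS) as 18,19-O-isopropylidene acetal F10.
- 9-BBN followed by NaBO3·4H2O adds anti-Markovnikov from the face opposite the C10 methyl to give 17-alcohol F11 (axial CH2OH).
- Dess–Martin periodinane gives axial aldehyde acetonide F12.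
- DBU equilibrates it to equatorial aldehyde acetonide F13.
- Aqueous AcOH/THF removes the acetonide to give 14.

## Further compounds

F1 | step 1 | 3,14,19-tri-O-acetylandrographolide | C[C@@]12CC[C@H]([C@@]([C@H]1CCC(=C)[C@H]2C/C=C/3\[C@@H](COC3=O)OC(C)=O)(C)COC(C)=O)OC(C)=O
F2 | step 1 | 3,19-di-O-acetyl-14-deoxyandrographolide | C[C@@]12CC[C@H]([C@@]([C@H]1CCC(=C)[C@H]2CCC3=CCOC3=O)(C)COC(C)=O)OC(C)=O
F3 | step 4 | 19-O-TBS-14-deoxyandrographolide | C[C@@]12CC[C@H]([C@@]([C@H]1CCC(=C)[C@H]2CCC3=CCOC3=O)(C)CO[Si](C)(C)C(C)(C)C)O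
F4 | step 4 | 3-O-diethylsilyl-19-O-TBS-14-deoxyandrographolide | C[C@@]12CC[C@H]([C@@]([C@H]1CCC(=C)[C@H]2CCC3=CCOC3=O)(C)CO[Si](C)(C)C(C)(C)C)O[SiH](CC)CC
F5 | step 4 | 3-O,C18-oxasilolane of 19-O-TBS-14-deoxyandrographolide | C[C@@]12CC[C@H]3O[Si](CC)(CC)C[C@]3(CO[Si](C)(C)C(C)(C)C)[C@H]1CCC(=C)[C@H]2CCC1=CCOC1=O
F6 | step 4 | 18-hydroxy-19-O-TBS-14-deoxyandrographolide (3,18-diol) | C[C@@]12CC[C@H]([C@@]([C@H]1CCC(=C)[C@H]2CCC3=CCOC3=O)(CO)CO[Si](C)(C)C(C)(C)C)O
F7 | step 4 | 3,18-cyclic thionocarbonate of F6 | C[C@@]12CC[C@H]3OC(=S)OC[C@]3(CO[Si](C)(C)C(C)(C)C)[C@H]1CCC(=C)[C@H]2CCC1=CCOC1=O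
F8 | step 4 | O18 S-tributylstannyl thiocarbonate of 19-O-TBS-18-hydroxyandrograpanin | C[C@@]12CCC[C@@]([C@H]1CCC(=C)[C@H]2CCC1=CCOC1=O)(COC(=O)S[Sn](CCCC)(CCCC)CCCC)CO[Si](C)(C)C(C)(C)C
F9 | step 4 | 18-hydroxy-19-O-TBS-andrograpanin | C[C@@]12CCC[C@@]([C@H]1CCC(=C)[C@H]2CCC1=CCOC1=O)(CO)CO[Si](C)(C)C(C)(C)C
F10 | step 5 | 18,19-O-isopropylidene acetal of 11 | C[C@@]12CCCC3(COC(C)(C)OC3)[C@H]1CCC(=C)[C@H]2CCC1=CCOC1=O
F11 | step 5 | 17-hydroxy acetonide (axial CH2OH at C8) | C[C@@]12CCCC3(COC(C)(C)OC3)[C@H]1CC[C@@H](CO)[C@H]2CCC1=CCOC1=O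
F12 | step 5 | 17-oxo acetonide, axial formyl at C8 | C[C@@]12CCCC3(COC(C)(C)OC3)[C@H]1CC[C@@H](C=O)[C@H]2CCC1=CCOC1=O
F13 | step 5 | 17-oxo acetonide, equatorial formyl at C8 | C[C@@]12CCCC3(COC(C)(C)OC3)[C@H]1CC[C@H](C=O)[C@H]2CCC1=CCOC1=O
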